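**Retrosynthetic overview**

- Target 28 is cut at the ester C–O bond into diol 19 and the O-silylated Z acid 25 (from crotonaldehyde through a Z vinyl iodide). The styrene C=C of 19 is cut to lactol 14 and benzylic phosphonate 16.
- Feature that carries the plan (pentenol chain numbered C1 = aryl carbinol carbon, C2 = methine, C3 = allylic CH2): C2, its CH2–O carbon with that oxygen, and C3 become a γ-lactone once C4 is a carbonyl carbon. C1, bonded to C2, is then the third carbon of a cyclopropane fused to that lactone across C2–C3, and is the donor carbon of a donor–acceptor cyclopropane.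
- Ring order: step 5 closes the cyclopropane and the γ-lactone together (3-oxabicyclo[3.1.0]hexan-2-one 9) from cinnamyl diazoacetate 8 and fixes C2. The lactone is opened and O-silylated; acid then cleaves the cyclopropane bond between the aryl carbon and the carboxyl-bearing carbon and closes the trans γ-aryl γ-lactone 13, which fixes C1.
- Lactone 13 is opened by reduction to the lactol and E-selective olefination. Desilylation, acylation of the primary hydroxyl and removal of the TBS group complete the synthesis.

Key step: step 5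

Assumption: Rh2(4S-MPPIM)4 is taken to give the (1R,5S,6S) lactone from E-cinnamyl diazoacetates, so the 4R catalyst (ligand from D-asparagine) is specified; if the sense is the reverse, the 4S catalyst is used and nothing else changes.

**Route**

Step 1
Reactants: 1 (E)-3,4-dimethoxycinnamic acid
Product: 2 methyl (E)-3-(3,4-dimethoxyphenyl)prop-2-enoate
Conditions: MeOH, H2SO4 (cat.), reflux
Reagents that add atoms: methanol, CO
Why: Fischer esterification in excess methanol drives the equilibrium to the ester and leaves the E-alkene untouched.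

Step 2
Reactants: 2 methyl (E)-3-(3,4-dimethoxyphenyl)prop-2-enoate
Product: 4 (E)-3-(3,4-dimethoxyphenyl)prop-2-en-1-ol, via (E)-3,4-dimethoxycinnamaldehyde 3 (not isolated)
Conditions: i-Bu2AlH (2.5 equiv), CH2Cl2, −78 → 0 °C; aq. potassium sodium tartrate
Reagents that add atoms: none
Why: Ester reduction with i-Bu2AlH proceeds by 1,2-hydride delivery through the aldehyde to the allylic alcohol without reducing the styrenyl double bond.

Step 3
Reactants: 4 (E)-3-(3,4-dimethoxyphenyl)prop-2-en-1-ol; 5 bromoacetyl bromide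
Product: 6 (E)-3-(3,4-dimethoxyphenyl)prop-2-enyl 2-bromoacetate
Conditions: NaHCO3, MeCN, 0 °C
Reagents that add atoms: none
Why: O-acylation (nucleophilic acyl substitution) occurs at the acyl bromide, which is far more electrophilic than the alkyl bromide, while NaHCO3 removes HBr so that the electron-rich cinnamyl system is not ionised.

Step 4
Reactants: 6 (E)-3-(3,4-dimethoxyphenyl)prop-2-enyl 2-bromoacetate
Product: 8 (E)-3-(3,4-dimethoxyphenyl)prop-2-enyl 2-diazoacetate, via N-alkylated N,N'-ditosylhydrazine 7 (not isolated)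
Conditions: TsNHNHTs, DBU, THF, 0 °C
Reagents that add atoms: N,N'-ditosylhydrazine, Cc1ccc(cc1)S(=O)(=O)NNS(=O)(=O)c1ccc(C)cc1
Why: Diazoacetate formation from a bromoacetate: N-alkylation of the ditosylhydrazine gives 7, from which DBU expels two p-toluenesulfinate ions, conditions mild enough for the allylic ester (8 is used promptly and kept cold).

Step 5
Reactants: 8 (E)-3-(3,4-dimethoxyphenyl)prop-2-enyl 2-diazoacetate
Product: 9 (1S,5R,6R)-6-(3,4-dimethoxyphenyl)-3-oxabicyclo[3.1.0]hexan-2-one (aryl exo)
Conditions: Rh2(4R-MPPIM)4 [dirhodium tetrakis(methyl (4R)-2-oxo-1-(3-phenylpropanoyl)imidazolidine-4-carboxylate)] (1 mol %), CH2Cl2, reflux, 8 added over 10 h at high dilution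
Reagents that add atoms: none
Why: The divalent-rhodium carboxamidate extrudes N2 from the diazoacetate and the resulting electrophilic metal carbenoid transfers its carbon to the tethered E-alkene in one asynchronous [2+1] event, making the C1–C5 and C1–C6 bonds; the closest known reaction type is the enantioselective intramolecular cyclopropanation of allylic diazoacetates by chiral dirhodium carboxamidates, where E-disubstituted substrates call for the imidazolidinone ligand. The three-membered ring closes by this [2+1] addition and the γ-lactone closes in the same event as a five-membered ring, exo with respect to the alkene (the carbenoid carbon bonds to the nearer alkene carbon C5 and the second bond to C6 lies outside the lactone), the fusion being necessarily cis. C5 and C6 keep the trans relation of the E-alkene because the addition is stereospecific, which places the aryl group exo, and C1 is forced cis to the tether, so a single diastereomer is expected; the absolute configuration at all three centres follows from the alkene face that the chiral ligand sphere of the catalyst leaves open to the carbenoid. The step needs enantioface selection and chemoselectivity for cyclopropanation over carbene dimerisation, allylic C–H insertion, dipolar cycloaddition of the diazo group and attack on the electron-rich arene; the short ester tether, the electron-rich alkene, the carboxamidate ligands and slow addition at high dilution should secure them.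

Step 6
Reactants: 9 (1S,5R,6R)-6-(3,4-dimethoxyphenyl)-3-oxabicyclo[3.1.0]hexan-2-one
Product: 10 potassium (1S,2R,3R)-3-(3,4-dimethoxyphenyl)-2-(hydroxymethyl)cyclopropane-1-carboxylate
Conditions: KOH (1.05 equiv), MeOH–H2O, rt; evaporate, toluene azeotrope
Reagents that add atoms: potassium hydroxide, [K+].[OH-]
Why: Saponification of the strained cis-fused lactone gives the hydroxy carboxylate, which is kept as its salt because the free cis hydroxy acid would relactonise; the cyclopropane centres should not epimerise under aqueous hydroxide.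

Step 7
Reactants: 10 potassium (1S,2R,3R)-3-(3,4-dimethoxyphenyl)-2-(hydroxymethyl)cyclopropane-1-carboxylate
Product: 12 (1S,2R,3R)-2-[(tert-butyldiphenylsilyl)oxymethyl]-3-(3,4-dimethoxyphenyl)cyclopropane-1-carboxylic acid, via bis-silylated silyl ester 11 (not isolated)
Conditions: TBDPSCl (2.5 equiv), imidazole, DMF, rt; then K2CO3, MeOH–THF–H2O, rt; aq. HCl to pH 3–4, 0 °C
Reagents that add atoms: tert-butyl(chloro)diphenylsilane, CC(C)(C)[Si](Cl)(c1ccccc1)c1ccccc1
Why: Silyl ether formation on the primary alcohol, with the carboxylate silylated as well, followed by selective carbonate hydrolysis of the labile silyl ester, is the standard way to trap an opened lactone as its O-silyl hydroxy acid; no stereocentre is touched and any material that recloses is lactone 9, which can be recycled.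

Step 8
Reactants: 12 (1S,2R,3R)-2-[(tert-butyldiphenylsilyl)oxymethyl]-3-(3,4-dimethoxyphenyl)cyclopropane-1-carboxylic acid
Product: 13 (4R,5S)-4-[(tert-butyldiphenylsilyl)oxymethyl]-5-(3,4-dimethoxyphenyl)oxolan-2-one (4,5-trans)
Conditions: CF3CO2H (5 equiv), CH2Cl2–(CF3)2CHOH (4:1), 0.01 M, 0 °C → rt
Reagents that add atoms: none
Why: Acid-promoted ring-opening lactonisation of a donor–acceptor cyclopropane: the protonated carboxyl group pulls and the 3,4-dimethoxyphenyl group pushes, so the C1–C3 bond breaks heterolytically, and the benzylic cation is captured by the carboxyl oxygen in a five-membered closure that places the aryl group trans to the neighbouring CH2OTBDPS group (substrate control, reinforced by reversible ionisation of the benzylic C–O bond), which sets C5 as S while C4 keeps the configuration from step 5; the acid-stable TBDPS ether prevents reclosure to 9.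

Step 9
Reactants: 13 (4R,5S)-4-[(tert-butyldiphenylsilyl)oxymethyl]-5-(3,4-dimethoxyphenyl)oxolan-2-one
Product: 14 (4R,5S)-4-[(tert-butyldiphenylsilyl)oxymethyl]-5-(3,4-dimethoxyphenyl)oxolan-2-ol (both C2 epimers)
Conditions: i-Bu2AlH (1.2 equiv), CH2Cl2, −78 °C; aq. potassium sodium tartrate
Reagents that add atoms: none
Why: Partial reduction of a γ-lactone stops at the lactol because the tetrahedral aluminium alkoxide is stable at −78 °C; the two ring stereocentres are not involved and the anomeric mixture is of no consequence.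

Step 10
Reactants: 15 4-(chloromethyl)-1,2-dimethoxybenzene
Product: 16 diethyl (3,4-dimethoxybenzyl)phosphonate
Conditions: P(OEt)3, neat, 130 °C
Reagents that add atoms: triethyl phosphite, CCOP(OCC)OCC
Why: Michaelis–Arbuzov reaction of a reactive benzylic chloride, driven by loss of volatile chloroethane.

Step 11
Reactants: 14 (4R,5S)-4-[(tert-butyldiphenylsilyl)oxymethyl]-5-(3,4-dimethoxyphenyl)oxolan-2-ol; 16 diethyl (3,4-dimethoxybenzyl)phosphonate
Product: 18 (1S,2R,4E)-2-[(tert-butyldiphenylsilyl)oxymethyl]-1,5-bis(3,4-dimethoxyphenyl)pent-4-en-1-ol, via open-chain hydroxy aldehyde 17 (not isolated)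
Conditions: 16 (3 equiv), KOtBu (3 equiv), THF, 0 °C; then 14, 0 °C → rt
Reagents that add atoms: none
Why: Horner–Wadsworth–Emmons olefination of a lactol: base opens the lactol to aldehyde 17 (as its alkoxide), the semistabilised benzylic phosphonate carbanion adds reversibly and eliminates through the less crowded adduct to give the E-styrene, and the liberated alkoxide cannot re-add to an unactivated styrene; both stereocentres are spectators.

Step 12
Reactants: 18 (1S,2R,4E)-2-[(tert-butyldiphenylsilyl)oxymethyl]-1,5-bis(3,4-dimethoxyphenyl)pent-4-en-1-ol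
Product: 19 (1S,2R,4E)-1,5-bis(3,4-dimethoxyphenyl)-2-(hydroxymethyl)pent-4-en-1-ol
Conditions: Bu4NF, THF, rt
Reagents that add atoms: none
Why: Fluoride cleavage of the silyl ether frees the primary hydroxyl; any isomer formed in step 11 by silyl migration to the secondary oxygen converges on the same diol.

Step 13
Reactants: 20 (E)-but-2-enal (crotonaldehyde)
Product: 21 (Z)-2-iodobut-2-enal
Conditions: I2, K2CO3, DMAP (cat.), THF–H2O, rt
Reagents that add atoms: iodine, II
Why: α-Iodination of an enal by nucleophile-catalysed conjugate addition, iodination of the enolate and elimination, which should return the more stable isomer with CH3 trans to CHO and therefore cis to iodine.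

Step 14
Reactants: 21 (Z)-2-iodobut-2-enal
Product: 22 (Z)-2-iodobut-2-en-1-ol
Conditions: NaBH4, CeCl3·7H2O, MeOH, 0 °C
Reagents that add atoms: none
Why: Luche 1,2-reduction of the enal leaves the vinyl iodide and its geometry intact.

Step 15
Reactants: 22 (Z)-2-iodobut-2-en-1-ol
Product: 23 tert-butyl{[(Z)-2-iodobut-2-enyl]oxy}dimethylsilane
Conditions: TBSCl, imidazole, CH2Cl2, rt
Reagents that add atoms: tert-butyl(chloro)dimethylsilane, CC(C)(C)[Si](C)(C)Cl
Why: Standard silyl ether formation masks the hydroxyl for the organolithium step and for the later acylation.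

Step 16
Reactants: 23 tert-butyl{[(Z)-2-iodobut-2-enyl]oxy}dimethylsilane
Product: 25 (Z)-2-{[(tert-butyldimethylsilyl)oxy]methyl}but-2-enoic acid, via vinyllithium 24 (not isolated)
Conditions: t-BuLi (2.1 equiv), Et2O, −78 °C, 20 min; CO2, −78 → 0 °C; aq. HCl to pH 3, 0 °C
Reagents that add atoms: carbon dioxide, O=C=O
Why: Iodine–lithium exchange on a vinyl iodide and carboxylation both proceed with retention of alkene geometry, so CO2H ends cis to CH3 (the Z, angelate-type acid); short contact at −78 °C is meant to forestall silyl migration or loss of silanolate from 24.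

Step 17
Reactants: 19 (1S,2R,4E)-1,5-bis(3,4-dimethoxyphenyl)-2-(hydroxymethyl)pent-4-en-1-ol; 25 (Z)-2-{[(tert-butyldimethylsilyl)oxy]methyl}but-2-enoic acid
Product: 27 (2R,4E)-5-(3,4-dimethoxyphenyl)-2-[(S)-(3,4-dimethoxyphenyl)(hydroxy)methyl]pent-4-enyl (Z)-2-{[(tert-butyldimethylsilyl)oxy]methyl}but-2-enoate, via mixed anhydride 26 (not isolated)
Conditions: 2,4,6-Cl3C6H2COCl, Et3N, toluene, rt; then 19 (1.0 equiv), toluene, 60 °C
Reagents that add atoms: none
Why: Yamaguchi-type mixed-anhydride esterification run without a nucleophilic amine catalyst, which could isomerise the Z acyl unit by reversible conjugate addition; the unhindered primary hydroxyl should react well ahead of the branched secondary benzylic one.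

Step 18
Reactants: 27 (2R,4E)-5-(3,4-dimethoxyphenyl)-2-[(S)-(3,4-dimethoxyphenyl)(hydroxy)methyl]pent-4-enyl (Z)-2-{[(tert-butyldimethylsilyl)oxy]methyl}but-2-enoate
Product: 28 (2R,4E)-5-(3,4-dimethoxyphenyl)-2-[(S)-(3,4-dimethoxyphenyl)(hydroxy)methyl]pent-4-enyl (Z)-2-(hydroxymethyl)but-2-enoate
Conditions: HF·pyridine, pyridine, THF, 0 °C → rt
Reagents that add atoms: none
Why: Buffered fluoride desilylation of a primary TBS ether is nearly neutral, so the electron-rich benzylic alcohol should not ionise, the ester should not migrate and the Z-enoate should not isomerise.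

**Compound list**

1 | (E)-3,4-dimethoxycinnamic acid | OC(=O)/C=C/c1ccc(OC)c(OC)c1 | starting material
2 | methyl (E)-3-(3,4-dimethoxyphenyl)prop-2-enoate | COC(=O)/C=C/c1ccc(OC)c(OC)c1 | intermediate
3 | (E)-3,4-dimethoxycinnamaldehyde | O=C/C=C/c1ccc(OC)c(OC)c1 | intermediate (not isolated)
4 | (E)-3-(3,4-dimethoxyphenyl)prop-2-en-1-ol | OC/C=C/c1ccc(OC)c(OC)c1 | intermediate
5 | bromoacetyl bromide | BrCC(=O)Br | starting material
6 | (E)-3-(3,4-dimethoxyphenyl)prop-2-enyl 2-bromoacetate | BrCC(=O)OC/C=C/c1ccc(OC)c(OC)c1 | intermediate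
7 | (E)-3-(3,4-dimethoxyphenyl)prop-2-enyl 2-[1,2-bis(4-methylphenylsulfonyl)hydrazin-1-yl]acetate | Cc1ccc(cc1)S(=O)(=O)NN(CC(=O)OC/C=C/c2ccc(OC)c(OC)c2)S(=O)(=O)c1ccc(C)cc1 | intermediate (not isolated)
8 | (E)-3-(3,4-dimethoxyphenyl)prop-2-enyl 2-diazoacetate | [N-]=[N+]=CC(=O)OC/C=C/c1ccc(OC)c(OC)c1 | intermediate
9 | (1S,5R,6R)-6-(3,4-dimethoxyphenyl)-3-oxabicyclo[3.1.0]hexan-2-one | O=C1OC[C@H]2[C@@H]1[C@@H]2c3ccc(OC)c(OC)c3 | intermediate
10 | potassium (1S,2R,3R)-3-(3,4-dimethoxyphenyl)-2-(hydroxymethyl)cyclopropane-1-carboxylate | OC[C@H]1[C@@H](C(=O)[O-])[C@@H]1c2ccc(OC)c(OC)c2.[K+] | intermediate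
11 | tert-butyldiphenylsilyl (1S,2R,3R)-2-[(tert-butyldiphenylsilyl)oxymethyl]-3-(3,4-dimethoxyphenyl)cyclopropane-1-carboxylate | CC(C)(C)[Si](c1ccccc1)(c1ccccc1)OC[C@H]1[C@@H](C(=O)O[Si](c2ccccc2)(c2ccccc2)C(C)(C)C)[C@@H]1c1ccc(OC)c(OC)c1 | intermediate (not isolated)
12 | (1S,2R,3R)-2-[(tert-butyldiphenylsilyl)oxymethyl]-3-(3,4-dimethoxyphenyl)cyclopropane-1-carboxylic acid | CC(C)(C)[Si](c1ccccc1)(c1ccccc1)OC[C@H]1[C@@H](C(=O)O)[C@@H]1c1ccc(OC)c(OC)c1 | intermediate
13 | (4R,5S)-4-[(tert-butyldiphenylsilyl)oxymethyl]-5-(3,4-dimethoxyphenyl)oxolan-2-one | O=C1C[C@H](CO[Si](c2ccccc2)(c2ccccc2)C(C)(C)C)[C@@H](c2ccc(OC)c(OC)c2)O1 | intermediate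
14 | (4R,5S)-4-[(tert-butyldiphenylsilyl)oxymethyl]-5-(3,4-dimethoxyphenyl)oxolan-2-ol (C2 epimers) | OC1C[C@H](CO[Si](c2ccccc2)(c2ccccc2)C(C)(C)C)[C@@H](c2ccc(OC)c(OC)c2)O1 | intermediate
15 | 4-(chloromethyl)-1,2-dimethoxybenzene | ClCc1ccc(OC)c(OC)c1 | starting material
16 | diethyl (3,4-dimethoxybenzyl)phosphonate | CCOP(=O)(Cc1ccc(OC)c(OC)c1)OCC | intermediate
17 | (3R,4S)-3-[(tert-butyldiphenylsilyl)oxymethyl]-4-(3,4-dimethoxyphenyl)-4-hydroxybutanal | O=CC[C@H](CO[Si](c1ccccc1)(c1ccccc1)C(C)(C)C)[C@@H](c1ccc(OC)c(OC)c1)O | intermediate (not isolated)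
18 | (1S,2R,4E)-2-[(tert-butyldiphenylsilyl)oxymethyl]-1,5-bis(3,4-dimethoxyphenyl)pent-4-en-1-ol | CC(C)(C)[Si](c1ccccc1)(c1ccccc1)OC[C@@H](C/C=C/c1ccc(OC)c(OC)c1)[C@H](O)c1ccc(OC)c(OC)c1 | intermediate
19 | (1S,2R,4E)-1,5-bis(3,4-dimethoxyphenyl)-2-(hydroxymethyl)pent-4-en-1-ol | OC[C@@H](C/C=C/c1ccc(OC)c(OC)c1)[C@H](O)c1ccc(OC)c(OC)c1 | intermediate
20 | (E)-but-2-enal (crotonaldehyde) | C/C=C/C=O | starting material
21 | (Z)-2-iodobut-2-enal | C/C=C(/C=O)I | intermediate
22 | (Z)-2-iodobut-2-en-1-ol | C/C=C(/CO)I | intermediate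
23 | tert-butyl{[(Z)-2-iodobut-2-enyl]oxy}dimethylsilane | C/C=C(/CO[Si](C)(C)C(C)(C)C)I | intermediate
24 | {(E)-1-[(tert-butyldimethylsilyl)oxy]but-2-en-2-yl}lithium | C/C=C(/CO[Si](C)(C)C(C)(C)C)[Li] | intermediate (not isolated)
25 | (Z)-2-{[(tert-butyldimethylsilyl)oxy]methyl}but-2-enoic acid | C/C=C(/CO[Si](C)(C)C(C)(C)C)C(=O)O | intermediate
26 | (Z)-2-{[(tert-butyldimethylsilyl)oxy]methyl}but-2-enoic 2,4,6-trichlorobenzoic anhydride | C/C=C(/CO[Si](C)(C)C(C)(C)C)C(=O)OC(=O)c1c(Cl)cc(Cl)cc1Cl | intermediate (not isolated)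
27 | (2R,4E)-5-(3,4-dimethoxyphenyl)-2-[(S)-(3,4-dimethoxyphenyl)(hydroxy)methyl]pent-4-enyl (Z)-2-{[(tert-butyldimethylsilyl)oxy]methyl}but-2-enoate | C/C=C(/CO[Si](C)(C)C(C)(C)C)C(=O)OC[C@@H](C/C=C/c1ccc(OC)c(OC)c1)[C@H](O)c1ccc(OC)c(OC)c1 | intermediate
28 | (2R,4E)-5-(3,4-dimethoxyphenyl)-2-[(S)-(3,4-dimethoxyphenyl)(hydroxy)methyl]pent-4-enyl (Z)-2-(hydroxymethyl)but-2-enoate | C/C=C(/CO)C(=O)OC[C@@H](C/C=C/c1ccc(OC)c(OC)c1)[C@H](O)c1ccc(OC)c(OC)c1 | target

**Step count and risks**

Total step count: 18. Longest linear sequence: 13 steps (steps 1–9, 11, 12, 17, 18).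

Steps most likely to fail:

1. Step 8. What may go wrong: capture of the benzylic cation with too little preference for the trans lactone, loss of a proton from the cation or its arylation of another electron-rich ring, and acidolysis of the silyl ether with reclosure to 9. The fallback replaces substrate control by reagent control at the carbinol carbon. The lactone mixture is taken through steps 9 and 11, and the fallback sets out from 18 accompanied by its C1 epimer, (1R,2R,4E)-2-[(tert-butyldiphenylsilyl)oxymethyl]-1,5-bis(3,4-dimethoxyphenyl)pent-4-en-1-ol F1. Both are oxidised with Dess–Martin periodinane (NaHCO3, CH2Cl2, 0 °C) to the single aryl ketone (2R,4E)-2-[(tert-butyldiphenylsilyl)oxymethyl]-1,5-bis(3,4-dimethoxyphenyl)pent-4-en-1-one F2. Corey–Bakshi–Shibata reduction of this ketone with 2-methyl-CBS-oxazaborolidine (the enantiomer chosen for the required C1 configuration) and catecholborane (toluene, −78 °C) should deliver the 1S alcohol, and the route is rejoined at 18.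

2. Step 11. What may go wrong: slow olefination of the lactol-masked aldehyde by the weakly nucleophilic benzylic carbanion, competing enolisation and self-condensation of the open aldehyde, and incomplete E selectivity. The fallback sets out from lactol 14. Wittig methylenation (Ph3PCH3Br, KOtBu, THF, 0 °C → rt) should give the terminal alkene (1S,2R)-2-[(tert-butyldiphenylsilyl)oxymethyl]-1-(3,4-dimethoxyphenyl)pent-4-en-1-ol F3. Cross-metathesis of this alkene with commercial 3,4-dimethoxystyrene (second-generation Hoveyda–Grubbs catalyst, CH2Cl2, 40 °C) should then give the E-styrene, and the route is rejoined at 18.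

3. Step 17. What may go wrong: Z-to-E isomerisation of the activated acyl unit during a slow acyl transfer, and acylation of the secondary hydroxyl. The fallback forms the ester by O-alkylation, so the acyl group is never activated. It sets out from diol 19, whose primary hydroxyl is sulfonylated selectively (TsCl 1.05 equiv, pyridine, CH2Cl2, 0 °C) to (2R,4E)-5-(3,4-dimethoxyphenyl)-2-[(S)-(3,4-dimethoxyphenyl)(hydroxy)methyl]pent-4-enyl 4-methylbenzenesulfonate F4. Acid 25 is converted with Cs2CO3 in DMF into caesium (Z)-2-{[(tert-butyldimethylsilyl)oxy]methyl}but-2-enoate F5, which displaces the sulfonate (DMF, 50 °C) in an SN2 reaction, and the route is rejoined at 27.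

**Further compounds**

F1 | step 8 | (1R,2R,4E)-2-[(tert-butyldiphenylsilyl)oxymethyl]-1,5-bis(3,4-dimethoxyphenyl)pent-4-en-1-ol | CC(C)(C)[Si](c1ccccc1)(c1ccccc1)OC[C@@H](C/C=C/c1ccc(OC)c(OC)c1)[C@@H](O)c1ccc(OC)c(OC)c1
F2 | step 8 | (2R,4E)-2-[(tert-butyldiphenylsilyl)oxymethyl]-1,5-bis(3,4-dimethoxyphenyl)pent-4-en-1-one | CC(C)(C)[Si](c1ccccc1)(c1ccccc1)OC[C@@H](C/C=C/c1ccc(OC)c(OC)c1)C(=O)c1ccc(OC)c(OC)c1
F3 | step 11 | (1S,2R)-2-[(tert-butyldiphenylsilyl)oxymethyl]-1-(3,4-dimethoxyphenyl)pent-4-en-1-ol | CC(C)(C)[Si](c1ccccc1)(c1ccccc1)OC[C@@H](CC=C)[C@H](O)c1ccc(OC)c(OC)c1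
F4 | step 17 | (2R,4E)-5-(3,4-dimethoxyphenyl)-2-[(S)-(3,4-dimethoxyphenyl)(hydroxy)methyl]pent-4-enyl 4-methylbenzenesulfonate | Cc1ccc(cc1)S(=O)(=O)OC[C@@H](C/C=C/c1ccc(OC)c(OC)c1)[C@H](O)c1ccc(OC)c(OC)c1
F5 | step 17 | caesium (Z)-2-{[(tert-butyldimethylsilyl)oxy]methyl}but-2-enoate | C/C=C(/CO[Si](C)(C)C(C)(C)C)C(=O)[O-].[Cs+]
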